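**Plan**

Atom labels: C1 ring CH carrying the side chain, C2/C3 ring CH2, C4 ring CH(CH3), C4a/C8a ring-fusion carbons, C5/C6 the C–OH carbons, C7 the C–CO2H carbon, C8 aromatic CH; chain C11 = CH(C18H2OAc), C12–C14 = CH2, C15 = CH(CH3), C16 = CH2OAc; ring A is the arene, ring B the carbocycle; TBS = tert-butyldimethylsilyl.
Enabling feature: C1 and C4 are both benzylic CH carbons on the neighbouring arene carbons C8a and C4a and are linked only through C2–C3, so ring B can be stored as two ortho aryl–CH(R)–CH=CH2 arms and the 1,4-trans relation can be fixed before any ring exists.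
Retrosynthesis, in order: acetates and phenol methyl ethers; C7–CO2H (ortho-lithiation/CO2); C2–C3, as the C2=C3 alkene of a ring-closing metathesis; C1–C11 (iridium/amine α-allylation of a chain aldehyde); C4–CH3 (copper-catalysed SN2′ methylation); C13–C14 (copper-catalysed alkyl–alkyl coupling).
Forward: arene fragment 7 (steps 1–5) and chain aldehyde 13 (steps 6–9) are made separately and joined at C1–C11 (step 10); ring B is then closed on the preformed ring A (step 12), saturated, carboxylated at C7, and the protecting groups are exchanged (steps 13–17).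
Stereochemistry: C15 comes from (R)-3-bromo-2-methylpropan-1-ol, C4 from the chiral copper catalyst (step 4), C1 from the iridium ligand and C11 from the amine catalyst (both step 10); no later step touches these centres.

Key step: step 12

Assumption: the antipodes of the three chiral catalysts are assigned from the usual facial models ((S,S)-Taniaphos for 4R, the (R)-phosphoramidite–olefin ligand for 1S, the (R)-diarylprolinol silyl ether for 11S); each acts on its own centre, so a reversed sense at any one centre would be corrected by taking the mirror-image catalyst without changing the route.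

**Route**

Step 1
Reactants: 1 6-bromo-2,3-dimethoxybenzaldehyde
Product: 2 ethyl (2E)-3-(6-bromo-2,3-dimethoxyphenyl)prop-2-enoate
Conditions: (EtO)2P(O)CH2CO2Et, NaH, THF, 0 °C → rt
Reagents that add atoms: triethyl phosphonoacetate, CCOC(=O)CP(=O)(OCC)OCC
Why: Horner–Wadsworth–Emmons olefination of a non-enolisable aryl aldehyde with a stabilised phosphonate anion, in which reversible addition and syn-elimination of phosphate favour the E-enoate.

Step 2
Reactants: 2 ethyl (2E)-3-(6-bromo-2,3-dimethoxyphenyl)prop-2-enoate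
Product: 3 (2E)-3-(6-bromo-2,3-dimethoxyphenyl)prop-2-en-1-ol
Conditions: i-Bu2AlH (2.5 equiv), CH2Cl2, −78 °C; aq. potassium sodium tartrate
Reagents that add atoms: none
Why: 1,2-reduction of an enoate by an electrophilic aluminium hydride at low temperature gives the allylic alcohol and leaves the alkene geometry and the aryl bromide untouched.

Step 3
Reactants: 3 (2E)-3-(6-bromo-2,3-dimethoxyphenyl)prop-2-en-1-ol
Product: 4 1-bromo-2-[(1E)-3-bromoprop-1-en-1-yl]-3,4-dimethoxybenzene
Conditions: PBr3 (0.4 equiv), Et2O, 0 °C; used without storage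
Reagents that add atoms: phosphorus tribromide, BrP(Br)Br
Why: bromide displaces the phosphite ester of the primary allylic alcohol (SN2), and the E-configured primary bromide is also the thermodynamically preferred allylic isomer.

Step 4
Reactants: 4 1-bromo-2-[(1E)-3-bromoprop-1-en-1-yl]-3,4-dimethoxybenzene
Product: 5 1-bromo-2-[(2R)-but-3-en-2-yl]-3,4-dimethoxybenzene
Conditions: MeMgBr (1.2 equiv, slow addition), CuBr·SMe2 (5 mol%), (S,S)-Taniaphos [1-(α-(dimethylamino)-2-(diphenylphosphino)benzyl)-2-(diphenylphosphino)ferrocene] (6 mol%), CH2Cl2, −75 °C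
Reagents that add atoms: methylmagnesium bromide, C[Mg]Br
Why: copper-catalysed asymmetric allylic alkylation (SN2′) with a Grignard reagent, in which the diphosphine-bound methylcopper species adds anti to the leaving bromide at the benzylic γ-carbon and reductive elimination from the σ-allyl trivalent copper intermediate forms the C4–CH3 bond on the alkene face selected by the ligand (4R).

Step 5
Reactants: 5 1-bromo-2-[(2R)-but-3-en-2-yl]-3,4-dimethoxybenzene
Product: 7 1-{2-[(2R)-but-3-en-2-yl]-3,4-dimethoxyphenyl}prop-2-en-1-ol (both carbinol epimers), via aryllithium 6 (not isolated)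
Conditions: n-BuLi (1.05 equiv), THF, −78 °C; acrolein (1.5 equiv), −78 °C; H2O
Reagents that add atoms: acrolein, C=CC=O
Why: bromine–lithium exchange at −78 °C outruns deprotonation of the benzylic–allylic C4–H and the hard aryllithium adds 1,2 to acrolein; the carbinol centre is left unselected because it is erased on ionisation in step 10.

Step 6
Reactants: 8 (2R)-3-bromo-2-methylpropan-1-ol
Product: 9 [(2R)-3-bromo-2-methylpropoxy](tert-butyl)dimethylsilane
Conditions: TBSCl, imidazole, CH2Cl2, 0 °C → rt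
Reagents that add atoms: tert-butyldimethylsilyl chloride, CC(C)(C)[Si](C)(C)Cl
Why: imidazole-promoted silylation of a primary alcohol, which leaves the primary bromide and the adjacent stereocentre untouched.

Step 7
Reactants: 9 [(2R)-3-bromo-2-methylpropoxy](tert-butyl)dimethylsilane
Product: 10 tert-butyldimethyl{[(2S)-2-methylhept-6-en-1-yl]oxy}silane
Conditions: CH2=CHCH2CH2MgBr (1.5 equiv), Li2CuCl4 (3 mol%), THF/NMP, 0 °C → rt
Reagents that add atoms: but-3-en-1-ylmagnesium bromide, C=CCC[Mg]Br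
Why: Kochi-type copper-catalysed sp3–sp3 coupling of a primary alkyl bromide with a primary alkyl Grignard reagent forms C13–C14; C15 is not a reacting carbon and keeps its configuration (the descriptor changes only through priorities).

Step 8
Reactants: 10 tert-butyldimethyl{[(2S)-2-methylhept-6-en-1-yl]oxy}silane
Product: 12 (6S)-7-[(tert-butyldimethylsilyl)oxy]-6-methylheptan-1-ol, via B-alkyl-9-borabicyclo[3.3.1]nonane 11 (not isolated)
Conditions: 9-BBN, THF, 0 °C → rt; then NaOH, H2O2, 0 °C → rt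
Reagents that add atoms: hydrogen peroxide, OO
Why: anti-Markovnikov hydroboration of the terminal alkene by a bulky dialkylborane followed by oxidative C–B to C–O exchange gives the primary alcohol.

Step 9
Reactants: 12 (6S)-7-[(tert-butyldimethylsilyl)oxy]-6-methylheptan-1-ol
Product: 13 (6S)-7-[(tert-butyldimethylsilyl)oxy]-6-methylheptanal
Conditions: Dess–Martin periodinane, NaHCO3, CH2Cl2, 0 °C → rt
Reagents that add atoms: none
Why: Dess–Martin oxidation stops at the aldehyde under buffered conditions and tolerates the silyl ether.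

Step 10
Reactants: 7 1-{2-[(2R)-but-3-en-2-yl]-3,4-dimethoxyphenyl}prop-2-en-1-ol; 13 (6S)-7-[(tert-butyldimethylsilyl)oxy]-6-methylheptanal (2 equiv)
Product: 15 (2S,3S)-3-{2-[(2R)-but-3-en-2-yl]-3,4-dimethoxyphenyl}-2-{(4S)-5-[(tert-butyldimethylsilyl)oxy]-4-methylpentyl}pent-4-en-1-ol, via pent-4-enal 14 (not isolated)
Conditions: [Ir(cod)Cl]2 (3 mol%), (R)-4-(5H-dibenzo[b,f]azepin-5-yl)dinaphtho[2,1-d:1′,2′-f][1,3,2]dioxaphosphepine (12 mol%), (R)-2-{bis[3,5-bis(trifluoromethyl)phenyl][(trimethylsilyl)oxy]methyl}pyrrolidine (15 mol%), (MeO)2P(O)OH (0.5 equiv), ClCH2CH2Cl, 25 °C; then MeOH, NaBH4, 0 °C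
Reagents that add atoms: none
Why: stereodivergent dual catalysis (iridium-catalysed branched-selective allylic substitution combined with enamine catalysis), in which the iridium–phosphoramidite/olefin complex ionises both carbinol epimers of 7 to one (η3-allyl)iridium species and fixes the face attacked at the benzylic terminus (C1, 1S), the enamine from 13 and the prolinol silyl ether exposes one face of its α-carbon (C11, 11S), and reduction in the same flask protects the epimerisable aldehyde α-centre.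

Step 11
Reactants: 15 (2S,3S)-3-{2-[(2R)-but-3-en-2-yl]-3,4-dimethoxyphenyl}-2-{(4S)-5-[(tert-butyldimethylsilyl)oxy]-4-methylpentyl}pent-4-en-1-ol
Product: 16 tert-butyl{[(2S,3S)-3-{2-[(2R)-but-3-en-2-yl]-3,4-dimethoxyphenyl}-2-{(4S)-5-[(tert-butyldimethylsilyl)oxy]-4-methylpentyl}pent-4-en-1-yl]oxy}dimethylsilane
Conditions: TBSCl, imidazole, DMF, rt
Reagents that add atoms: tert-butyldimethylsilyl chloride, CC(C)(C)[Si](C)(C)Cl
Why: routine silylation of the remaining primary alcohol gives a substrate with no free hydroxyl for the ruthenium and organolithium steps.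

Step 12
Reactants: 16 tert-butyl{[(2S,3S)-3-{2-[(2R)-but-3-en-2-yl]-3,4-dimethoxyphenyl}-2-{(4S)-5-[(tert-butyldimethylsilyl)oxy]-4-methylpentyl}pent-4-en-1-yl]oxy}dimethylsilane
Product: 17 (1S,4R)-1-{(2S,6S)-1,7-bis[(tert-butyldimethylsilyl)oxy]-6-methylheptan-2-yl}-5,6-dimethoxy-4-methyl-1,4-dihydronaphthalene
Conditions: second-generation Grubbs catalyst RuCl2(=CHPh)(H2IMes)(PCy3) (5 mol%), degassed CH2Cl2 (0.005 M), 40 °C, argon
Reagents that add atoms: none
Why: The benzylidene of the catalyst is exchanged for the less hindered C3 vinyl terminus, the resulting ruthenium alkylidene adds to the C2 vinyl group held next to it on ring A, and the ruthenacyclobutane opens to the C2=C3 alkene with loss of ethylene, which makes the closure irreversible. The closest known reaction type is ring-closing metathesis of ortho-bis(1-substituted allyl)benzenes to 1,4-dihydronaphthalenes. Ring B closes as a six-membered ring by alkene–alkene metathesis between two monosubstituted terminal alkenes, and the ring size allows only the cis alkene. No stereocentre is formed; C1, C4, C11 and C15 are saturated carbons that the carbene never binds, so the 1,4-trans relation fixed in steps 4 and 10 passes unchanged into the ring. The step needs cyclisation in preference to oligomerisation and no migration of C2=C3 into conjugation with ring A; the ortho placement of the two arms together with high dilution secures the first, and a short reaction at 40 °C under argon, followed directly by step 13, guards against ruthenium hydride isomerisation and air aromatisation.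

Step 13
Reactants: 17 (1S,4R)-1-{(2S,6S)-1,7-bis[(tert-butyldimethylsilyl)oxy]-6-methylheptan-2-yl}-5,6-dimethoxy-4-methyl-1,4-dihydronaphthalene
Product: 18 (1S,4R)-1-{(2S,6S)-1,7-bis[(tert-butyldimethylsilyl)oxy]-6-methylheptan-2-yl}-5,6-dimethoxy-4-methyl-1,2,3,4-tetrahydronaphthalene
Conditions: 2-O2NC6H4SO2NHNH2 (excess, in portions), Et3N, CH2Cl2, rt, argon
Reagents that add atoms: none
Why: diimide reduction, a concerted metal-free syn transfer of two hydrogens to the cis alkene, so no metal hydride is present that could move the double bond to C1 or C4 and scramble those centres.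

Step 14
Reactants: 18 (1S,4R)-1-{(2S,6S)-1,7-bis[(tert-butyldimethylsilyl)oxy]-6-methylheptan-2-yl}-5,6-dimethoxy-4-methyl-1,2,3,4-tetrahydronaphthalene
Product: 20 (5R,8S)-8-{(2S,6S)-1,7-bis[(tert-butyldimethylsilyl)oxy]-6-methylheptan-2-yl}-3,4-dimethoxy-5-methyl-5,6,7,8-tetrahydronaphthalene-2-carboxylic acid, via C7-lithio arene 19 (not isolated)
Conditions: n-BuLi (1.5 equiv), TMEDA, Et2O, 0 °C, 2 h; CO2 (gas), −78 °C → rt; 1 M HCl to pH 3, 0 °C
Reagents that add atoms: carbon dioxide, O=C=O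
Why: directed ortho-metalation, in which the C6 methoxy group steers lithiation to C7, the only ring C–H ortho to an oxygen, and the aryllithium is carboxylated by CO2.

Step 15
Reactants: 20 (5R,8S)-8-{(2S,6S)-1,7-bis[(tert-butyldimethylsilyl)oxy]-6-methylheptan-2-yl}-3,4-dimethoxy-5-methyl-5,6,7,8-tetrahydronaphthalene-2-carboxylic acid
Product: 21 (5R,8S)-8-[(2S,6S)-1,7-dihydroxy-6-methylheptan-2-yl]-3,4-dimethoxy-5-methyl-5,6,7,8-tetrahydronaphthalene-2-carboxylic acid
Conditions: HF·pyridine, THF/pyridine, 0 °C → rt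
Reagents that add atoms: none
Why: fluoride-driven cleavage of the two primary silyl ethers (Si–F bond formation) leaves the aryl methyl ethers and the acid unchanged, and removes silicon before BBr3, which could turn silyl ethers into bromides.

Step 16
Reactants: 21 (5R,8S)-8-[(2S,6S)-1,7-dihydroxy-6-methylheptan-2-yl]-3,4-dimethoxy-5-methyl-5,6,7,8-tetrahydronaphthalene-2-carboxylic acid
Product: 23 (5R,8S)-8-[(2S,6S)-1,7-bis(acetyloxy)-6-methylheptan-2-yl]-3,4-dimethoxy-5-methyl-5,6,7,8-tetrahydronaphthalene-2-carboxylic acid, via mixed acetic anhydride 22 (not isolated)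
Conditions: Ac2O, pyridine, DMAP (cat.), CH2Cl2, rt; then H2O, rt
Reagents that add atoms: acetic anhydride, CC(=O)OC(C)=O
Why: DMAP-catalysed acetylation esterifies both primary alcohols, while the carboxyl group is acylated only as far as a mixed anhydride that water returns to the free acid.

Step 17
Reactants: 23 (5R,8S)-8-[(2S,6S)-1,7-bis(acetyloxy)-6-methylheptan-2-yl]-3,4-dimethoxy-5-methyl-5,6,7,8-tetrahydronaphthalene-2-carboxylic acid
Product: 24 (5R,8S)-8-[(2S,6S)-1,7-bis(acetyloxy)-6-methylheptan-2-yl]-3,4-dihydroxy-5-methyl-5,6,7,8-tetrahydronaphthalene-2-carboxylic acid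
Conditions: BBr3 (5 equiv), CH2Cl2, −78 → −10 °C; ice-water
Reagents that add atoms: none
Why: Lewis acid demethylation of aryl methyl ethers (bromide attack on the O-methyl of the boron-complexed ether) is helped at C6 by the neighbouring carboxyl group and at C5 by formation of the cyclic catechol borate, and is run cold enough that the primary acetates should be cleaved far more slowly.

**Compound list**

1 | 6-bromo-2,3-dimethoxybenzaldehyde | COc1ccc(Br)c(C=O)c1OC | starting material
2 | ethyl (2E)-3-(6-bromo-2,3-dimethoxyphenyl)prop-2-enoate | CCOC(=O)/C=C/c1c(Br)ccc(OC)c1OC | intermediate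
3 | (2E)-3-(6-bromo-2,3-dimethoxyphenyl)prop-2-en-1-ol | OC/C=C/c1c(Br)ccc(OC)c1OC | intermediate
4 | 1-bromo-2-[(1E)-3-bromoprop-1-en-1-yl]-3,4-dimethoxybenzene | BrC/C=C/c1c(Br)ccc(OC)c1OC | intermediate
5 | 1-bromo-2-[(2R)-but-3-en-2-yl]-3,4-dimethoxybenzene | COc1ccc(Br)c([C@H](C)C=C)c1OC | intermediate
6 | {2-[(2R)-but-3-en-2-yl]-3,4-dimethoxyphenyl}lithium | COc1ccc([Li])c([C@H](C)C=C)c1OC | intermediate
7 | 1-{2-[(2R)-but-3-en-2-yl]-3,4-dimethoxyphenyl}prop-2-en-1-ol, both carbinol epimers | COc1ccc(C(O)C=C)c([C@H](C)C=C)c1OC | intermediate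
8 | (2R)-3-bromo-2-methylpropan-1-ol | OC[C@@H](C)CBr | starting material
9 | [(2R)-3-bromo-2-methylpropoxy](tert-butyl)dimethylsilane | CC(C)(C)[Si](C)(C)OC[C@@H](C)CBr | intermediate
10 | tert-butyldimethyl{[(2S)-2-methylhept-6-en-1-yl]oxy}silane | CC(C)(C)[Si](C)(C)OC[C@@H](C)CCCC=C | intermediate
11 | 9-{(6S)-7-[(tert-butyldimethylsilyl)oxy]-6-methylheptyl}-9-borabicyclo[3.3.1]nonane | CC(C)(C)[Si](C)(C)OC[C@@H](C)CCCCCB1C2CCCC1CCC2 | intermediate
12 | (6S)-7-[(tert-butyldimethylsilyl)oxy]-6-methylheptan-1-ol | CC(C)(C)[Si](C)(C)OC[C@@H](C)CCCCCO | intermediate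
13 | (6S)-7-[(tert-butyldimethylsilyl)oxy]-6-methylheptanal | CC(C)(C)[Si](C)(C)OC[C@@H](C)CCCCC=O | intermediate
14 | (2S,3S)-3-{2-[(2R)-but-3-en-2-yl]-3,4-dimethoxyphenyl}-2-{(4S)-5-[(tert-butyldimethylsilyl)oxy]-4-methylpentyl}pent-4-enal | CC(C)(C)[Si](C)(C)OC[C@@H](C)CCC[C@H](C=O)[C@H](C=C)c1ccc(OC)c(OC)c1[C@H](C)C=C | intermediate
15 | (2S,3S)-3-{2-[(2R)-but-3-en-2-yl]-3,4-dimethoxyphenyl}-2-{(4S)-5-[(tert-butyldimethylsilyl)oxy]-4-methylpentyl}pent-4-en-1-ol | CC(C)(C)[Si](C)(C)OC[C@@H](C)CCC[C@H](CO)[C@H](C=C)c1ccc(OC)c(OC)c1[C@H](C)C=C | intermediate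
16 | tert-butyl{[(2S,3S)-3-{2-[(2R)-but-3-en-2-yl]-3,4-dimethoxyphenyl}-2-{(4S)-5-[(tert-butyldimethylsilyl)oxy]-4-methylpentyl}pent-4-en-1-yl]oxy}dimethylsilane (metathesis precursor) | CC(C)(C)[Si](C)(C)OC[C@@H](C)CCC[C@H](CO[Si](C)(C)C(C)(C)C)[C@H](C=C)c1ccc(OC)c(OC)c1[C@H](C)C=C | intermediate
17 | (1S,4R)-1-{(2S,6S)-1,7-bis[(tert-butyldimethylsilyl)oxy]-6-methylheptan-2-yl}-5,6-dimethoxy-4-methyl-1,4-dihydronaphthalene (metathesis product) | CC(C)(C)[Si](C)(C)OC[C@@H](C)CCC[C@H](CO[Si](C)(C)C(C)(C)C)[C@@H]1C=C[C@@H](C)c2c1ccc(OC)c2OC | intermediate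
18 | (1S,4R)-1-{(2S,6S)-1,7-bis[(tert-butyldimethylsilyl)oxy]-6-methylheptan-2-yl}-5,6-dimethoxy-4-methyl-1,2,3,4-tetrahydronaphthalene | CC(C)(C)[Si](C)(C)OC[C@@H](C)CCC[C@H](CO[Si](C)(C)C(C)(C)C)[C@@H]1CC[C@@H](C)c2c1ccc(OC)c2OC | intermediate
19 | C7-lithio derivative of 18 (lithium on the ring carbon ortho to the C6 methoxy group) | CC(C)(C)[Si](C)(C)OC[C@@H](C)CCC[C@H](CO[Si](C)(C)C(C)(C)C)[C@@H]1CC[C@@H](C)c2c1cc([Li])c(OC)c2OC | intermediate
20 | (5R,8S)-8-{(2S,6S)-1,7-bis[(tert-butyldimethylsilyl)oxy]-6-methylheptan-2-yl}-3,4-dimethoxy-5-methyl-5,6,7,8-tetrahydronaphthalene-2-carboxylic acid | CC(C)(C)[Si](C)(C)OC[C@@H](C)CCC[C@H](CO[Si](C)(C)C(C)(C)C)[C@@H]1CC[C@@H](C)c2c1cc(C(=O)O)c(OC)c2OC | intermediate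
21 | (5R,8S)-8-[(2S,6S)-1,7-dihydroxy-6-methylheptan-2-yl]-3,4-dimethoxy-5-methyl-5,6,7,8-tetrahydronaphthalene-2-carboxylic acid | OC[C@@H](C)CCC[C@H](CO)[C@@H]1CC[C@@H](C)c2c1cc(C(=O)O)c(OC)c2OC | intermediate
22 | mixed anhydride of 23 with acetic acid (acetic (5R,8S)-8-[(2S,6S)-1,7-bis(acetyloxy)-6-methylheptan-2-yl]-3,4-dimethoxy-5-methyl-5,6,7,8-tetrahydronaphthalene-2-carboxylic anhydride) | CC(=O)OC[C@@H](C)CCC[C@H](COC(C)=O)[C@@H]1CC[C@@H](C)c2c1cc(C(=O)OC(C)=O)c(OC)c2OC | intermediate
23 | (5R,8S)-8-[(2S,6S)-1,7-bis(acetyloxy)-6-methylheptan-2-yl]-3,4-dimethoxy-5-methyl-5,6,7,8-tetrahydronaphthalene-2-carboxylic acid | CC(=O)OC[C@@H](C)CCC[C@H](COC(C)=O)[C@@H]1CC[C@@H](C)c2c1cc(C(=O)O)c(OC)c2OC | intermediate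
24 | (5R,8S)-8-[(2S,6S)-1,7-bis(acetyloxy)-6-methylheptan-2-yl]-3,4-dihydroxy-5-methyl-5,6,7,8-tetrahydronaphthalene-2-carboxylic acid (CNP0245723.2) | CC(=O)OC[C@@H](C)CCC[C@H](COC(C)=O)[C@@H]1CC[C@@H](C)c2c1cc(C(=O)O)c(O)c2O | target

**Step count and risks**

Total: 17 steps. Longest linear sequence: 13 steps (1 to 24 through steps 1–5 and 10–17); the chain aldehyde 13 takes 4 steps (6–9) from 8.

Step 4. With bromine and methoxy flanking the allyl unit, methyl transfer may drift to the unhindered terminus (linear product) and facial discrimination may drop.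

Step 10. Ionisation of the hindered carbinol may be slow, diastereocontrol may erode if the fixed C4 centre and the catalyst pair are mismatched, and the aldehyde α-centre may epimerise before reduction. The fallback sets out from 5 and 13 and returns at 17; it replaces the catalytic allylation by an Ireland–Claisen rearrangement with chirality transfer.
- Bromine–lithium exchange on 5 (n-BuLi, THF, −78 °C) and quenching with DMF would give 2-[(2R)-but-3-en-2-yl]-3,4-dimethoxybenzaldehyde F1.
- Wittig reaction with Ph3P=CHC(O)CH3 would give (3E)-4-{2-[(2R)-but-3-en-2-yl]-3,4-dimethoxyphenyl}but-3-en-2-one F2.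
- Reduction with catecholborane and (S)-2-methyl-CBS-oxazaborolidine (toluene, −78 °C) would give (2R,3E)-4-{2-[(2R)-but-3-en-2-yl]-3,4-dimethoxyphenyl}but-3-en-2-ol F3.
- Pinnick oxidation of 13 (NaClO2, NaH2PO4, 2-methylbut-2-ene) would give (6S)-7-[(tert-butyldimethylsilyl)oxy]-6-methylheptanoic acid F4.
- Steglich esterification of F3 with F4 (DCC, DMAP) would give (2R,3E)-4-{2-[(2R)-but-3-en-2-yl]-3,4-dimethoxyphenyl}but-3-en-2-yl (6S)-7-[(tert-butyldimethylsilyl)oxy]-6-methylheptanoate F5.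
- Enolisation with LiN(i-Pr)2 in THF at −78 °C, silylation with Me3SiCl and warming should rearrange F5 through a chair transition state (carbinol methyl equatorial, C12 cis to the allylic oxygen). This should give the 2,3-anti acid (2S,3S,4E)-3-{2-[(2R)-but-3-en-2-yl]-3,4-dimethoxyphenyl}-2-{(4S)-5-[(tert-butyldimethylsilyl)oxy]-4-methylpentyl}hex-4-enoic acid F6, which carries a propenyl group at C1.
- LiAlH4 would reduce F6 to (2S,3S,4E)-3-{2-[(2R)-but-3-en-2-yl]-3,4-dimethoxyphenyl}-2-{(4S)-5-[(tert-butyldimethylsilyl)oxy]-4-methylpentyl}hex-4-en-1-ol F7.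
- TBSCl/imidazole would give tert-butyl{[(2S,3S,4E)-3-{2-[(2R)-but-3-en-2-yl]-3,4-dimethoxyphenyl}-2-{(4S)-5-[(tert-butyldimethylsilyl)oxy]-4-methylpentyl}hex-4-en-1-yl]oxy}dimethylsilane F8.
- The ruthenium catalyst of step 12 would close F8 to 17 with loss of propene in place of ethylene.

Step 17. The primary acetates may be lost (O-acyl cleavage or exchange for bromide) while BBr3 removes the methyl ethers. The fallback sets out from 21 and returns at 24; it demethylates before the acetates exist and then acylates selectively. BBr3 (CH2Cl2, −78 → 0 °C) on 21 should give (5R,8S)-8-[(2S,6S)-1,7-dihydroxy-6-methylheptan-2-yl]-3,4-dihydroxy-5-methyl-5,6,7,8-tetrahydronaphthalene-2-carboxylic acid F9. Immobilised Candida antarctica lipase B with vinyl acetate (THF, 30 °C) should then acetylate only the two primary alcohols, since this enzyme does not acylate phenols, to give 24.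

**Further compounds**

F1 | step 10 | 2-[(2R)-but-3-en-2-yl]-3,4-dimethoxybenzaldehyde | COc1ccc(C=O)c([C@H](C)C=C)c1OC
F2 | step 10 | (3E)-4-{2-[(2R)-but-3-en-2-yl]-3,4-dimethoxyphenyl}but-3-en-2-one | COc1ccc(/C=C/C(C)=O)c([C@H](C)C=C)c1OC
F3 | step 10 | (2R,3E)-4-{2-[(2R)-but-3-en-2-yl]-3,4-dimethoxyphenyl}but-3-en-2-ol | COc1ccc(/C=C/[C@@H](C)O)c([C@H](C)C=C)c1OC
F4 | step 10 | (6S)-7-[(tert-butyldimethylsilyl)oxy]-6-methylheptanoic acid | CC(C)(C)[Si](C)(C)OC[C@@H](C)CCCCC(=O)O
F5 | step 10 | (2R,3E)-4-{2-[(2R)-but-3-en-2-yl]-3,4-dimethoxyphenyl}but-3-en-2-yl (6S)-7-[(tert-butyldimethylsilyl)oxy]-6-methylheptanoate | CC(C)(C)[Si](C)(C)OC[C@@H](C)CCCCC(=O)O[C@H](C)/C=C/c1ccc(OC)c(OC)c1[C@H](C)C=C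
F6 | step 10 | (2S,3S,4E)-3-{2-[(2R)-but-3-en-2-yl]-3,4-dimethoxyphenyl}-2-{(4S)-5-[(tert-butyldimethylsilyl)oxy]-4-methylpentyl}hex-4-enoic acid | CC(C)(C)[Si](C)(C)OC[C@@H](C)CCC[C@H](C(=O)O)[C@H](/C=C/C)c1ccc(OC)c(OC)c1[C@H](C)C=C
F7 | step 10 | (2S,3S,4E)-3-{2-[(2R)-but-3-en-2-yl]-3,4-dimethoxyphenyl}-2-{(4S)-5-[(tert-butyldimethylsilyl)oxy]-4-methylpentyl}hex-4-en-1-ol | CC(C)(C)[Si](C)(C)OC[C@@H](C)CCC[C@H](CO)[C@H](/C=C/C)c1ccc(OC)c(OC)c1[C@H](C)C=C
F8 | step 10 | tert-butyl{[(2S,3S,4E)-3-{2-[(2R)-but-3-en-2-yl]-3,4-dimethoxyphenyl}-2-{(4S)-5-[(tert-butyldimethylsilyl)oxy]-4-methylpentyl}hex-4-en-1-yl]oxy}dimethylsilane | CC(C)(C)[Si](C)(C)OC[C@@H](C)CCC[C@H](CO[Si](C)(C)C(C)(C)C)[C@H](/C=C/C)c1ccc(OC)c(OC)c1[C@H](C)C=C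
F9 | step 17 | (5R,8S)-8-[(2S,6S)-1,7-dihydroxy-6-methylheptan-2-yl]-3,4-dihydroxy-5-methyl-5,6,7,8-tetrahydronaphthalene-2-carboxylic acid | OC[C@@H](C)CCC[C@H](CO)[C@@H]1CC[C@@H](C)c2c1cc(C(=O)O)c(O)c2O
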